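- Read the first-step constant from the oak run, whose substrate fell to 83.5% by 8.00 min: the pseudo-first-order constant at 50.4 mM of partner is 0.0225 /min, so the substrate half-life is 30.8 min.

| flask | substrate | partner | remark | time |
|---|---|---|---|---|
| oak | 14 mM | 50.4 mM | run made earlier |  |
| maple | 56 mM | 50.4 mM | run made earlier |  |
| flask | 28 mM | 50.4 mM |  | 20 min |

- oak (time / min: substrate / %, first product / %, double product / %): 2.50: 93.8, 5.2, 0.2; 8.00: 83.5, 12.6, 3.9; 12.0: 76.2, 15.8, 8.0; 20.0: 64.3, 17.1, 16.2
- maple (time / min: substrate / %, first product / %, double product / %): 1.50: 96.4, 3.2, 0.3; 4.00: 91.4, 7.7, 0.9; 8.00: 84.4, 11.9, 3.6; 20.0: 71.6, 17.1, 11.0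

(readings scatter by 0.3 percentage points)

* how much substrate there is at 20 min, in percent of the substrate charged
* how much first product there is at 20 min, in percent of the substrate charged
* how much double product there is at 20 min, in percent of the substrate charged

- Apply the bench rule to the flask: with partner held at its charge, 20 min is 0.650 half-lives, which leaves 63.7% of the substrate.
- Find the border with the ratio of partner charged to the two equivalents that each substrate can take: oak has 1.80, maple 0.450, and the flask 0.900.
- Note that the flask ratio is below one, so partner is the limiting reagent for full double conversion, and its fall has to be counted. The maple run shows the failure: it kept 71.6% of its substrate at 20.0 min, more than the rule's 63.8%.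
- Correct the count. Average first product plus twice double product over the last oak and maple rows, taking one partner per first product and two per double product, and estimate that the flask keeps 75.4% of its partner.
- Multiply the half-lives by the mean partner share, and call the result the partner-weighted half-life count 0.570. My reckoning leaves 67.4% of the flask's substrate.
- Set beside it the forecast, made by its own route: substrate 66.6%, first product 18.8%, double product 14.6%, with the remark “Late maple runs somewhat slower than partner depletion alone explains”.
- Read the flask: substrate 67.2%, first product 17.8%, double product 14.2%.

    substrate + partner → first product (k = 0.470 /M/min)
    partner + first product → double product (k = 1.50 /M/min)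
    double product ⇌ isomer of the product (K = 7.60, k = 0.0230 /min)
    partner + double product ⇌ idle adduct, settled at all times (K = 72.0 /M)

- The flask stands at an estimated 0.570 weighted half-lives, under one, with 67.2% of its substrate left and 68% of its partner, less than the 75.4% estimated. Count the neighbour flask charged with 200 mM of partner the same way: scale the half-lives by its charge and weight them with its 70.5% of partner left. That gives 2.20 half-lives and 21.8% of substrate. The neighbour flask holds 21.1% of substrate at 20.0 min.

The data are simulated on assumed constants; scatter was added.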